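**Plan** (atoms numbered as the heavy atoms of the target SMILES, C1 to O28)

- Feature: C5 and C21, the two carbonyl-level carbons of the 15-membered carbocycle, stand 1,5 through C4, C24 and C23. Joining them as C5=C21 turns these five atoms into a cyclopentene fused to a 12-membered ring (C5, C7–C10, C12, C13, C15, C17–C19, C21).
- Cuts, in order: lactone C26–O25; C5=O/C21=O back to C5=C21; C7–C8 (enolate alkylation); C19–C21 (sp3–sp2 Negishi); C9–C10 (C-allylation of a furan-derived pyranone).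
- Forward: tetrahydropyran (Achmatowicz), then cyclopentenyl triflate, then C19–C21 coupling, 12-ring by C7–C8 alkylation, 15-ring by ozonolysis, lactone last.
- Stereochemistry, pyran arm: C19 from methyl (R)-3-hydroxybutanoate (inversion to the iodide, retention in the coupling); C17 by Noyori transfer hydrogenation; C13 by equilibration; C15 by L-Selectride; C10 by axial allylation.
- Stereochemistry, five-ring: C4 by cuprate addition anti to the silyloxy group of the (S)-enone; C24 by Mitsunobu inversion; C7 needs no control.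

Key step: step 27

Remark: the target SMILES has C4 and C24 both R, which puts the propyl group and the C24 oxygen cis on the five-membered template. Anti cuprate addition gives the trans pair, so the (S)-silyloxyenone is used and C24 is inverted afterwards (steps 18–21).

**Tetrahydropyran arm**

Step 1
Reactants: 1 methyl (R)-3-hydroxybutanoate
Product: 2 methyl (R)-3-(benzyloxy)butanoate
Conditions: BnOC(=NH)CCl3, TfOH (cat.), CH2Cl2/cyclohexane, 0 °C to rt
Reagents that add atoms: benzyl 2,2,2-trichloroacetimidate, N=C(OCc1ccccc1)C(Cl)(Cl)Cl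
Why: Acid-catalysed benzylation with the trichloroacetimidate protects the β-hydroxy ester without base, so neither elimination nor loss of the C19 configuration is expected.

Step 2
Reactants: 2 methyl (R)-3-(benzyloxy)butanoate
Product: 3 (R)-3-(benzyloxy)-N-methoxy-N-methylbutanamide
Conditions: MeNH(OMe)·HCl, i-PrMgCl, THF, −20 to 0 °C
Reagents that add atoms: N,O-dimethylhydroxylamine hydrochloride, CNOC.Cl
Why: Aminolysis of the methyl ester by the chloromagnesium amide (Weinreb amide formation) is routine for β-alkoxy esters.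

Step 3
Reactants: 3 (R)-3-(benzyloxy)-N-methoxy-N-methylbutanamide, 4 2,4-dimethylfuran
Product: 6 (R)-3-(benzyloxy)-1-(3,5-dimethylfuran-2-yl)butan-1-one, via (3,5-dimethylfuran-2-yl)lithium 5 (not isolated)
Conditions: 4, n-BuLi, THF, 0 °C; then 3, −78 to 0 °C
Reagents that add atoms: none
Why: Lithiation of the furan at its only free α-position and acylation by the Weinreb amide should stop at the ketone because the chelated tetrahedral adduct survives until work-up.

Step 4
Reactants: 6 (R)-3-(benzyloxy)-1-(3,5-dimethylfuran-2-yl)butan-1-one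
Product: 7 (1S,3R)-3-(benzyloxy)-1-(3,5-dimethylfuran-2-yl)butan-1-ol
Conditions: RuCl(p-cymene)[(S,S)-TsDPEN] (1 mol %), HCO2H/Et3N (5:2), rt
Reagents that add atoms: none
Why: Noyori asymmetric transfer hydrogenation of the 2-acylfuran (an aryl alkyl ketone) should set C17 under catalyst control, the (S,S)-ligand giving the (S)-carbinol.

Step 5
Reactants: 7 (1S,3R)-3-(benzyloxy)-1-(3,5-dimethylfuran-2-yl)butan-1-ol
Product: 8 (2S)-2-[(2R)-2-(benzyloxy)propyl]-6-hydroxy-4,6-dimethyl-2H-pyran-3(6H)-one (C6 anomers)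
Conditions: NBS, NaHCO3, NaOAc, THF/H2O (4:1), 0 °C
Reagents that add atoms: water, O
Why: The Achmatowicz oxidative ring expansion carries C17 over unchanged and turns the furan carbons into C15 (ketone), C13, C12 and the C10 hemiketal.

Step 6
Reactants: 8 (2S)-2-[(2R)-2-(benzyloxy)propyl]-6-hydroxy-4,6-dimethyl-2H-pyran-3(6H)-one
Product: 9 (2S,6R)-2-[(2R)-2-(benzyloxy)propyl]-6-methoxy-4,6-dimethyl-2H-pyran-3(6H)-one
Conditions: HC(OMe)3, BF3·OEt2 (cat.), Et2O, 0 °C
Reagents that add atoms: trimethyl orthoformate, COC(OC)OC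
Why: Lewis-acid ketal exchange should convert the tertiary hemiketal into the methyl ketal, with the axial (anomerically favoured) methoxy group trans to the C17 side chain.

Step 7
Reactants: 9 (2S,6R)-2-[(2R)-2-(benzyloxy)propyl]-6-methoxy-4,6-dimethyl-2H-pyran-3(6H)-one
Product: 11 (2S,4S,6R)-2-[(2R)-2-(benzyloxy)propyl]-6-methoxy-4,6-dimethyldihydro-2H-pyran-3(4H)-one, via C4-epimeric dihydropyranone 10 (not isolated)
Conditions: H2 (1 atm), Pd/C, pyridine, EtOAc, rt; then DBU (0.2 equiv), CH2Cl2, rt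
Reagents that add atoms: none
Why: Hydrogenation of the enone (pyridine suppresses benzyl ether hydrogenolysis) followed by base equilibration of the ketone α-centre should place the C13 methyl equatorial and cis to the C17 side chain, since the epimer suffers a 1,3-diaxial contact with the axial methoxy group.

Step 8
Reactants: 11 (2S,4S,6R)-2-[(2R)-2-(benzyloxy)propyl]-6-methoxy-4,6-dimethyldihydro-2H-pyran-3(4H)-one
Product: 12 (2S,3S,4S,6R)-2-[(2R)-2-(benzyloxy)propyl]-6-methoxy-4,6-dimethyltetrahydro-2H-pyran-3-ol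
Conditions: L-Selectride, THF, −78 °C
Reagents that add atoms: none
Why: The bulky hydride should attack the ketone from the equatorial side between its two equatorial neighbours and give the axial C15 alcohol, cis to the C13 methyl and the C17 side chain.

Step 9
Reactants: 12 (2S,3S,4S,6R)-2-[(2R)-2-(benzyloxy)propyl]-6-methoxy-4,6-dimethyltetrahydro-2H-pyran-3-ol
Product: 13 tert-butyl{[(2S,3S,4S,6R)-2-[(2R)-2-(benzyloxy)propyl]-6-methoxy-4,6-dimethyltetrahydro-2H-pyran-3-yl]oxy}dimethylsilane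
Conditions: TBSOTf, 2,6-lutidine, CH2Cl2, −78 °C
Reagents that add atoms: tert-butyldimethylsilyl trifluoromethanesulfonate, CC(C)(C)[Si](C)(C)OS(=O)(=O)C(F)(F)F
Why: The silyl triflate silylates the hindered axial alcohol, and the cold lutidine-buffered medium leaves the ketal intact.

Step 10
Reactants: 13 tert-butyl{[(2S,3S,4S,6R)-2-[(2R)-2-(benzyloxy)propyl]-6-methoxy-4,6-dimethyltetrahydro-2H-pyran-3-yl]oxy}dimethylsilane
Product: 14 (2S,4S,5S,6S)-2-allyl-6-[(2R)-2-(benzyloxy)propyl]-5-(tert-butyldimethylsilyloxy)-2,4-dimethyltetrahydro-2H-pyran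
Conditions: allylSiMe3, TMSOTf, CH2Cl2, −78 °C
Reagents that add atoms: allyltrimethylsilane, C=CC[Si](C)(C)C
Why: Ionisation of the ketal to the cyclic oxocarbenium ion and Hosomi–Sakurai allylation along the axial trajectory (Kishi-type C-glycosidation) should set the quaternary C10 with the new chain axial, trans to the C17 side chain, and the methyl equatorial.

Step 11
Reactants: 14 (2S,4S,5S,6S)-2-allyl-6-[(2R)-2-(benzyloxy)propyl]-5-(tert-butyldimethylsilyloxy)-2,4-dimethyltetrahydro-2H-pyran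
Product: 16 2-[(2R,4S,5S,6S)-6-[(2R)-2-(benzyloxy)propyl]-5-(tert-butyldimethylsilyloxy)-2,4-dimethyltetrahydro-2H-pyran-2-yl]ethan-1-ol, via pyran-2-ylacetaldehyde 15 (not isolated)
Conditions: O3, CH2Cl2/MeOH, −78 °C; then NaBH4, −78 to 0 °C
Reagents that add atoms: ozone, [O-][O+]=O
Why: Ozonolysis of the terminal alkene with reductive borohydride work-up shortens the allyl group to the two-carbon chain C9–C8 bearing the primary alcohol.

Step 12
Reactants: 16 2-[(2R,4S,5S,6S)-6-[(2R)-2-(benzyloxy)propyl]-5-(tert-butyldimethylsilyloxy)-2,4-dimethyltetrahydro-2H-pyran-2-yl]ethan-1-ol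
Product: 17 triethylsilyl ether of 16
Conditions: TESCl, imidazole, CH2Cl2, 0 °C
Reagents that add atoms: chlorotriethylsilane, CC[Si](CC)(CC)Cl
Why: Silylation gives a primary triethylsilyl ether that survives organolithium conditions and can later be cleaved in the presence of the secondary TBS ethers.

Step 13
Reactants: 17 triethylsilyl ether of 16
Product: 18 (2R)-1-[(2S,3S,4S,6R)-3-(tert-butyldimethylsilyloxy)-4,6-dimethyl-6-[2-(triethylsilyloxy)ethyl]tetrahydro-2H-pyran-2-yl]propan-2-ol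
Conditions: H2, Pd(OH)2/C, EtOAc, rt
Reagents that add atoms: none
Why: Hydrogenolysis removes the benzyl ether selectively, since no alkene is present and silyl ethers are stable in ethyl acetate.

Step 14
Reactants: 18 (2R)-1-[(2S,3S,4S,6R)-3-(tert-butyldimethylsilyloxy)-4,6-dimethyl-6-[2-(triethylsilyloxy)ethyl]tetrahydro-2H-pyran-2-yl]propan-2-ol
Product: 19 tert-butyl{[(2S,3S,4S,6R)-2-[(2S)-2-iodopropyl]-4,6-dimethyl-6-[2-(triethylsilyloxy)ethyl]tetrahydro-2H-pyran-3-yl]oxy}dimethylsilane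
Conditions: PPh3, I2, N-methylimidazole, CH2Cl2, −10 °C
Reagents that add atoms: iodine, II
Why: Appel iodination displaces the activated secondary alcohol by SN2 with inversion, and the cold buffered conditions limit iodide–iodide exchange, so the (S)-iodide should result.

**Cyclopentene arm**

Step 15
Reactants: 20 (S)-4-(tert-butyldimethylsilyloxy)cyclopent-2-en-1-one
Product: 21 (S)-4-(tert-butyldimethylsilyloxy)-2-iodocyclopent-2-en-1-one
Conditions: I2, pyridine, CH2Cl2, 0 °C to rt
Reagents that add atoms: iodine, II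
Why: α-Iodination of the enone by pyridine addition, iodination and elimination (Johnson procedure) is standard for this silyloxy enone.

Step 16
Reactants: 21 (S)-4-(tert-butyldimethylsilyloxy)-2-iodocyclopent-2-en-1-one, 22 methyl bromoacetate
Product: 24 methyl 2-[(3S)-3-(tert-butyldimethylsilyloxy)-5-oxocyclopent-1-en-1-yl]acetate, via bromo(2-methoxy-2-oxoethyl)zinc 23 (not isolated)
Conditions: 22, Zn (activated), THF, rt; then 21, Pd2(dba)3, XPhos, THF, rt
Reagents that add atoms: none
Why: Negishi-type coupling of the Reformatsky reagent (a zinc ester enolate) with the alkenyl iodide forms C5–C7 under neutral conditions that spare the base-sensitive silyloxy enone.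

Step 17
Reactants: 24 methyl 2-[(3S)-3-(tert-butyldimethylsilyloxy)-5-oxocyclopent-1-en-1-yl]acetate
Product: 26 methyl 2-[(4S,5S)-4-(tert-butyldimethylsilyloxy)-5-propyl-2-(trifluoromethanesulfonyloxy)cyclopent-1-en-1-yl]acetate, via bromomagnesium enolate 25 (not isolated)
Conditions: n-PrMgBr, CuBr·SMe2, THF, −78 °C; then Comins' reagent, −78 to 0 °C
Reagents that add atoms: n-propylmagnesium bromide, CCC[Mg]Br; N-(5-chloropyridin-2-yl)bis(trifluoromethanesulfonimide), FC(F)(F)S(=O)(=O)N(c1ccc(Cl)cn1)S(=O)(=O)C(F)(F)F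
Why: The cuprate should add anti to the silyloxy group (as in two-component prostaglandin couplings), fixing C4, and the regiodefined enolate is O-sulfonylated to the tetrasubstituted C5=C21 enol triflate.

Step 18
Reactants: 26 methyl 2-[(4S,5S)-4-(tert-butyldimethylsilyloxy)-5-propyl-2-(trifluoromethanesulfonyloxy)cyclopent-1-en-1-yl]acetate
Product: 27 methyl 2-[(4S,5S)-4-hydroxy-5-propyl-2-(trifluoromethanesulfonyloxy)cyclopent-1-en-1-yl]acetate
Conditions: HF·pyridine, THF/pyridine, 0 °C to rt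
Reagents that add atoms: none
Why: Buffered hydrogen fluoride cleaves the secondary silyl ether without attacking the enol triflate, which fluoride salts such as TBAF could cleave.

Step 19
Reactants: 27 methyl 2-[(4S,5S)-4-hydroxy-5-propyl-2-(trifluoromethanesulfonyloxy)cyclopent-1-en-1-yl]acetate
Product: 28 methyl 2-[(4R,5S)-4-(2-chloroacetoxy)-5-propyl-2-(trifluoromethanesulfonyloxy)cyclopent-1-en-1-yl]acetate
Conditions: ClCH2CO2H, PPh3, DIAD, toluene, 0 °C to rt
Reagents that add atoms: chloroacetic acid, OC(=O)CCl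
Why: Mitsunobu esterification with the acidic chloroacetic acid inverts the secondary carbinol by SN2 and so turns the trans C4/C24 pair into the cis pair of the target.

Step 20
Reactants: 28 methyl 2-[(4R,5S)-4-(2-chloroacetoxy)-5-propyl-2-(trifluoromethanesulfonyloxy)cyclopent-1-en-1-yl]acetate
Product: 29 methyl 2-[(4R,5S)-4-hydroxy-5-propyl-2-(trifluoromethanesulfonyloxy)cyclopent-1-en-1-yl]acetate
Conditions: K2CO3 (0.1 equiv), MeOH, 0 °C
Reagents that add atoms: none
Why: The activated chloroacetate undergoes methanolysis far faster than the methyl ester can change or the enol triflate can be attacked.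

Step 21
Reactants: 29 methyl 2-[(4R,5S)-4-hydroxy-5-propyl-2-(trifluoromethanesulfonyloxy)cyclopent-1-en-1-yl]acetate
Product: 30 methyl 2-[(4R,5S)-4-(tert-butyldimethylsilyloxy)-5-propyl-2-(trifluoromethanesulfonyloxy)cyclopent-1-en-1-yl]acetate
Conditions: TBSOTf, 2,6-lutidine, CH2Cl2, −78 °C
Reagents that add atoms: tert-butyldimethylsilyl trifluoromethanesulfonate, CC(C)(C)[Si](C)(C)OS(=O)(=O)C(F)(F)F
Why: Silylation protects the cis alcohol, which is hindered by the neighbouring propyl group, for the organozinc and enolate steps.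

**Union and endgame**

Step 22
Reactants: 19 tert-butyl{[(2S,3S,4S,6R)-2-[(2S)-2-iodopropyl]-4,6-dimethyl-6-[2-(triethylsilyloxy)ethyl]tetrahydro-2H-pyran-3-yl]oxy}dimethylsilane, 30 methyl 2-[(4R,5S)-4-(tert-butyldimethylsilyloxy)-5-propyl-2-(trifluoromethanesulfonyloxy)cyclopent-1-en-1-yl]acetate
Product: 33 methyl 2-[(4R,5S)-4-(tert-butyldimethylsilyloxy)-5-propyl-2-{(2S)-1-[(2S,3S,4S,6R)-3-(tert-butyldimethylsilyloxy)-4,6-dimethyl-6-[2-(triethylsilyloxy)ethyl]tetrahydro-2H-pyran-2-yl]propan-2-yl}cyclopent-1-en-1-yl]acetate, via secondary alkyllithium 31 (not isolated), via mixed alkylzinc 32 (not isolated)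
Conditions: 19, t-BuLi (2.2 equiv), pentane/Et2O, −100 °C; Me3SiCH2ZnBr·LiBr, −100 to −30 °C; then 30, Pd(OAc)2/CPhos (cat.), THF, −25 °C to rt
Reagents that add atoms: none
Why: Iodine–lithium exchange at −100 °C, transmetalation to zinc and Pd-catalysed Negishi coupling with the alkenyl triflate each proceed with retention at the secondary carbon (stereoretentive coupling of configurationally stable secondary alkylzinc reagents), so the iodide configuration should be carried into the C19–C21 bond.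

Step 23
Reactants: 33 (coupled product with C8 triethylsilyl ether)
Product: 34 primary alcohol of 33 (C8–OH; both TBS ethers retained)
Conditions: PPTS, MeOH/CH2Cl2, 0 °C
Reagents that add atoms: none
Why: Mild acid methanolysis cleaves the primary triethylsilyl ether much faster than the secondary TBS ethers.

Step 24
Reactants: 34 primary alcohol of 33
Product: 35 primary iodide (C8–I)
Conditions: PPh3, I2, imidazole, CH2Cl2, 0 °C to rt
Reagents that add atoms: iodine, II
Why: Appel iodination of the unhindered primary alcohol provides the electrophile for ring closure.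

Step 25
Reactants: 35 primary iodide (C8–I)
Product: 37 cyclopentene-fused 12-membered carbocycle, C7 methyl ester, C15 and C24 TBS ethers (4S,10S,13S,15S,17S,19S,24R; C7 epimers), via potassium dienolate 36 (not isolated)
Conditions: KHMDS, THF (1 mM, slow addition), −78 to 0 °C
Reagents that add atoms: none
Why: Deprotonation of the β,γ-unsaturated ester gives a dienolate that is alkylated at its α-carbon by the tethered primary iodide under high dilution (macrocyclic enolate alkylation, 12-exo-tet), forming C7–C8 with a C7 configuration that is of no consequence.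

Step 26
Reactants: 37 bis-TBS bicycle
Product: 38 cyclopentene-fused 12-membered carbocycle with free C15 and C24 hydroxyls and C7 methyl ester
Conditions: HF·pyridine, THF/pyridine, rt
Reagents that add atoms: none
Why: Both silyl ethers, including the hindered axial one at C15, are removed while the molecule holds nothing more sensitive than an alkene and an ester.

Step 27
Reactants: 38 cyclopentene-fused 12-membered diol ester
Product: 41 15-membered 5,21-diketone with C7 methyl ester and free C15 and C24 hydroxyls (4R,10S,13S,15S,17S,19S,24R; C7 epimers), via primary ozonide 39 (not isolated), via secondary ozonide 40 (not isolated)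
Conditions: O3, CH2Cl2, −78 °C (Sudan III end point); then PPh3, −78 °C to rt
Reagents that add atoms: ozone, [O-][O+]=O
Why: Ozone adds as a 1,3-dipole to the only C=C bond (C5=C21) to give primary ozonide 39, which cycloreverts to a ketone and a carbonyl oxide held together by the ring and recombines to ozonide 40, and triphenylphosphine reduces this to the C5 and C21 ketones. The closest known reaction is the ozonolytic ring expansion of bicyclo[10.3.0]pentadec-1(12)-enes to cyclopentadecane-1,5-diones (muscone route). No ring is closed by bond formation: the 15-membered ring appears because the bond shared by the five- and twelve-membered rings is cut, and the cyclopentene disappears with it. No stereocentre is formed; C4, C19 and C24 next to the new carbonyl groups should keep their configuration under the cold, neutral conditions, and C7 becomes the enolized carbon in the last step. Only chemoselectivity is needed, and it is secured by the single electron-rich tetrasubstituted alkene, which reacts far faster than the secondary alcohols or ether C–H bonds.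

Step 28
Reactants: 41 dihydroxy diketo ester
Product: 42 target
Conditions: CSA (cat.), 4 Å MS, CH2Cl2, rt
Reagents that add atoms: none
Why: Acid-catalysed intramolecular transesterification of the δ-hydroxy β-keto ester (6-exo-trig) closes the lactone, which enolizes to the 4-hydroxy-5,6-dihydropyran-2-one, so the C7 stereocentre vanishes and the β-acyloxy ketone never meets base.

**Compound list**

1 | methyl (R)-3-hydroxybutanoate | C[C@@H](O)CC(=O)OC | starting material
2 | methyl (R)-3-(benzyloxy)butanoate | C[C@@H](OCc1ccccc1)CC(=O)OC | intermediate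
3 | (R)-3-(benzyloxy)-N-methoxy-N-methylbutanamide | C[C@@H](OCc1ccccc1)CC(=O)N(C)OC | intermediate
4 | 2,4-dimethylfuran | Cc1cc(C)co1 | starting material
5 | (3,5-dimethylfuran-2-yl)lithium | [Li]c1oc(C)cc1C | intermediate
6 | (R)-3-(benzyloxy)-1-(3,5-dimethylfuran-2-yl)butan-1-one | C[C@@H](OCc1ccccc1)CC(=O)c1oc(C)cc1C | intermediate
7 | (1S,3R)-3-(benzyloxy)-1-(3,5-dimethylfuran-2-yl)butan-1-ol | Cc1cc(C)c(o1)[C@H](C[C@@H](C)OCc2ccccc2)O | intermediate
8 | (2S)-2-[(2R)-2-(benzyloxy)propyl]-6-hydroxy-4,6-dimethyl-2H-pyran-3(6H)-one (C6 anomers) | CC1(O)C=C(C)C(=O)[C@H](C[C@@H](C)OCc2ccccc2)O1 | intermediate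
9 | (2S,6R)-2-[(2R)-2-(benzyloxy)propyl]-6-methoxy-4,6-dimethyl-2H-pyran-3(6H)-one | CO[C@@]1(C)C=C(C)C(=O)[C@H](C[C@@H](C)OCc2ccccc2)O1 | intermediate
10 | (2S,6R)-2-[(2R)-2-(benzyloxy)propyl]-6-methoxy-4,6-dimethyldihydro-2H-pyran-3(4H)-one, C4 epimers | CO[C@@]1(C)CC(C)C(=O)[C@H](C[C@@H](C)OCc2ccccc2)O1 | intermediate
11 | (2S,4S,6R)-2-[(2R)-2-(benzyloxy)propyl]-6-methoxy-4,6-dimethyldihydro-2H-pyran-3(4H)-one | CO[C@@]1(C)C[C@H](C)C(=O)[C@H](C[C@@H](C)OCc2ccccc2)O1 | intermediate
12 | (2S,3S,4S,6R)-2-[(2R)-2-(benzyloxy)propyl]-6-methoxy-4,6-dimethyltetrahydro-2H-pyran-3-ol | CO[C@@]1(C)C[C@H](C)[C@H](O)[C@H](C[C@@H](C)OCc2ccccc2)O1 | intermediate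
13 | tert-butyl{[(2S,3S,4S,6R)-2-[(2R)-2-(benzyloxy)propyl]-6-methoxy-4,6-dimethyltetrahydro-2H-pyran-3-yl]oxy}dimethylsilane | CO[C@@]1(C)C[C@H](C)[C@H](O[Si](C)(C)C(C)(C)C)[C@H](C[C@@H](C)OCc2ccccc2)O1 | intermediate
14 | (2S,4S,5S,6S)-2-allyl-6-[(2R)-2-(benzyloxy)propyl]-5-(tert-butyldimethylsilyloxy)-2,4-dimethyltetrahydro-2H-pyran | C=CC[C@@]1(C)C[C@H](C)[C@H](O[Si](C)(C)C(C)(C)C)[C@H](C[C@@H](C)OCc2ccccc2)O1 | intermediate
15 | 2-[(2R,4S,5S,6S)-6-[(2R)-2-(benzyloxy)propyl]-5-(tert-butyldimethylsilyloxy)-2,4-dimethyltetrahydro-2H-pyran-2-yl]acetaldehyde | O=CC[C@@]1(C)C[C@H](C)[C@H](O[Si](C)(C)C(C)(C)C)[C@H](C[C@@H](C)OCc2ccccc2)O1 | intermediate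
16 | 2-[(2R,4S,5S,6S)-6-[(2R)-2-(benzyloxy)propyl]-5-(tert-butyldimethylsilyloxy)-2,4-dimethyltetrahydro-2H-pyran-2-yl]ethan-1-ol | OCC[C@@]1(C)C[C@H](C)[C@H](O[Si](C)(C)C(C)(C)C)[C@H](C[C@@H](C)OCc2ccccc2)O1 | intermediate
17 | triethylsilyl ether of 16 | CC[Si](CC)(CC)OCC[C@@]1(C)C[C@H](C)[C@H](O[Si](C)(C)C(C)(C)C)[C@H](C[C@@H](C)OCc2ccccc2)O1 | intermediate
18 | (2R)-1-[(2S,3S,4S,6R)-3-(tert-butyldimethylsilyloxy)-4,6-dimethyl-6-[2-(triethylsilyloxy)ethyl]tetrahydro-2H-pyran-2-yl]propan-2-ol | CC[Si](CC)(CC)OCC[C@@]1(C)C[C@H](C)[C@H](O[Si](C)(C)C(C)(C)C)[C@H](C[C@@H](C)O)O1 | intermediate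
19 | tert-butyl{[(2S,3S,4S,6R)-2-[(2S)-2-iodopropyl]-4,6-dimethyl-6-[2-(triethylsilyloxy)ethyl]tetrahydro-2H-pyran-3-yl]oxy}dimethylsilane | CC[Si](CC)(CC)OCC[C@@]1(C)C[C@H](C)[C@H](O[Si](C)(C)C(C)(C)C)[C@H](C[C@H](C)I)O1 | intermediate
20 | (S)-4-(tert-butyldimethylsilyloxy)cyclopent-2-en-1-one | O=C1C=C[C@@H](O[Si](C)(C)C(C)(C)C)C1 | starting material
21 | (S)-4-(tert-butyldimethylsilyloxy)-2-iodocyclopent-2-en-1-one | O=C1C(I)=C[C@@H](O[Si](C)(C)C(C)(C)C)C1 | intermediate
22 | methyl bromoacetate | BrCC(=O)OC | starting material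
23 | bromo(2-methoxy-2-oxoethyl)zinc | COC(=O)C[Zn]Br | intermediate
24 | methyl 2-[(3S)-3-(tert-butyldimethylsilyloxy)-5-oxocyclopent-1-en-1-yl]acetate | COC(=O)CC1=C[C@@H](O[Si](C)(C)C(C)(C)C)CC1=O | intermediate
25 | bromomagnesium enolate of the trans 3-propyl-4-silyloxy ketone | CCC[C@H]1C(CC(=O)OC)=C(O[Mg]Br)C[C@@H]1O[Si](C)(C)C(C)(C)C | intermediate
26 | methyl 2-[(4S,5S)-4-(tert-butyldimethylsilyloxy)-5-propyl-2-(trifluoromethanesulfonyloxy)cyclopent-1-en-1-yl]acetate | CCC[C@H]1C(CC(=O)OC)=C(OS(=O)(=O)C(F)(F)F)C[C@@H]1O[Si](C)(C)C(C)(C)C | intermediate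
27 | methyl 2-[(4S,5S)-4-hydroxy-5-propyl-2-(trifluoromethanesulfonyloxy)cyclopent-1-en-1-yl]acetate | CCC[C@H]1C(CC(=O)OC)=C(OS(=O)(=O)C(F)(F)F)C[C@@H]1O | intermediate
28 | methyl 2-[(4R,5S)-4-(2-chloroacetoxy)-5-propyl-2-(trifluoromethanesulfonyloxy)cyclopent-1-en-1-yl]acetate | CCC[C@H]1C(CC(=O)OC)=C(OS(=O)(=O)C(F)(F)F)C[C@H]1OC(=O)CCl | intermediate
29 | methyl 2-[(4R,5S)-4-hydroxy-5-propyl-2-(trifluoromethanesulfonyloxy)cyclopent-1-en-1-yl]acetate | CCC[C@H]1C(CC(=O)OC)=C(OS(=O)(=O)C(F)(F)F)C[C@H]1O | intermediate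
30 | methyl 2-[(4R,5S)-4-(tert-butyldimethylsilyloxy)-5-propyl-2-(trifluoromethanesulfonyloxy)cyclopent-1-en-1-yl]acetate | CCC[C@H]1C(CC(=O)OC)=C(OS(=O)(=O)C(F)(F)F)C[C@H]1O[Si](C)(C)C(C)(C)C | intermediate
31 | secondary alkyllithium from 19 (Li at C19, configuration retained) | CC[Si](CC)(CC)OCC[C@@]1(C)C[C@H](C)[C@H](O[Si](C)(C)C(C)(C)C)[C@H](C[C@H](C)[Li])O1 | intermediate
32 | mixed alkyl(trimethylsilylmethyl)zinc from 31 | CC[Si](CC)(CC)OCC[C@@]1(C)C[C@H](C)[C@H](O[Si](C)(C)C(C)(C)C)[C@H](C[C@H](C)[Zn]C[Si](C)(C)C)O1 | intermediate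
33 | methyl 2-[(4R,5S)-4-(tert-butyldimethylsilyloxy)-5-propyl-2-{(2S)-1-[(2S,3S,4S,6R)-3-(tert-butyldimethylsilyloxy)-4,6-dimethyl-6-[2-(triethylsilyloxy)ethyl]tetrahydro-2H-pyran-2-yl]propan-2-yl}cyclopent-1-en-1-yl]acetate | CC[Si](CC)(CC)OCC[C@@]1(C)C[C@H](C)[C@H](O[Si](C)(C)C(C)(C)C)[C@H](C[C@H](C)C2=C(CC(=O)OC)[C@H](CCC)[C@H](O[Si](C)(C)C(C)(C)C)C2)O1 | intermediate
34 | primary alcohol of 33 (C8–OH) | OCC[C@@]1(C)C[C@H](C)[C@H](O[Si](C)(C)C(C)(C)C)[C@H](C[C@H](C)C2=C(CC(=O)OC)[C@H](CCC)[C@H](O[Si](C)(C)C(C)(C)C)C2)O1 | intermediate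
35 | primary iodide (C8–I) | ICC[C@@]1(C)C[C@H](C)[C@H](O[Si](C)(C)C(C)(C)C)[C@H](C[C@H](C)C2=C(CC(=O)OC)[C@H](CCC)[C@H](O[Si](C)(C)C(C)(C)C)C2)O1 | intermediate
36 | potassium dienolate of 35 | ICC[C@@]1(C)C[C@H](C)[C@H](O[Si](C)(C)C(C)(C)C)[C@H](C[C@H](C)C2=C(C=C(O[K])OC)[C@H](CCC)[C@H](O[Si](C)(C)C(C)(C)C)C2)O1 | intermediate
37 | cyclopentene-fused 12-membered carbocycle, C7 methyl ester, C15 and C24 TBS ethers (4S,10S,13S,15S,17S,19S,24R; C7 epimers) | CCC[C@H]1C=4C(C(=O)OC)CC[C@@]3(C)C[C@H](C)[C@H](O[Si](C)(C)C(C)(C)C)[C@H](C[C@H](C)C4C[C@H]1O[Si](C)(C)C(C)(C)C)O3 | intermediate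
38 | cyclopentene-fused 12-membered carbocycle, C7 methyl ester, free C15 and C24 hydroxyls (4S,10S,13S,15S,17S,19S,24R; C7 epimers) | CCC[C@H]1C=4C(C(=O)OC)CC[C@@]3(C)C[C@H](C)[C@H](O)[C@H](C[C@H](C)C4C[C@H]1O)O3 | intermediate
39 | primary ozonide (1,2,3-trioxolane across C5–C21) | CCC[C@H]1C45C(C(=O)OC)CC[C@@]3(C)C[C@H](C)[C@H](O)[C@H](C[C@H](C)C4(OOO5)C[C@H]1O)O3 | intermediate
40 | secondary ozonide (1,2,4-trioxolane bridging C5 and C21) | CCC[C@H]1C4(OO5)C(C(=O)OC)CC[C@@]3(C)C[C@H](C)[C@H](O)[C@H](C[C@H](C)C5(O4)C[C@H]1O)O3 | intermediate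
41 | 15-membered 5,21-diketone, C7 methyl ester, free C15 and C24 hydroxyls (4R,10S,13S,15S,17S,19S,24R; C7 epimers) | CCC[C@H]1C(=O)C(C(=O)OC)CC[C@@]3(C)C[C@H](C)[C@H](O)[C@H](C[C@H](C)C(=O)C[C@H]1O)O3 | intermediate
42 | target | CCC[C@H]1C(O)=C2CC[C@@]3(C)C[C@H](C)[C@H](O)[C@H](C[C@H](C)C(=O)C[C@H]1OC2=O)O3 | target

**Step count and risks**

Total: 28 steps. Longest linear sequence: 21 steps (steps 1–14, then 22–28).

Steps most likely to fail:

1. Step 22. The configuration at C19 may be lost during iodine–lithium exchange or transmetalation, the secondary alkylpalladium may undergo β-hydride elimination and chain walking, and oxidative addition and coupling at the hindered tetrasubstituted triflate may be slow. The fallback sets out from 18 and 30 and returns at 33. Oxidation of 18 (Dess–Martin periodinane) gives the methyl ketone F1, and kinetic enolization (KHMDS, PhNTf2, −78 °C) gives the terminal enol triflate F2. Triflate 30 is converted to the pinacol boronate F3 (B2pin2, PdCl2(dppf), KOPh). Suzuki–Miyaura coupling of F2 with F3 gives the diene F4. Its 1,1-disubstituted C19=C20 bond is then hydrogenated with a chiral iridium P,N catalyst, which selects the face and leaves the tetrasubstituted ring alkene untouched.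

2. Step 25. Intermolecular alkylation and elimination of the iodide may outrun closure of the 12-membered ring, whose strain across the 2,6-trans-bridged pyran is unknown. The fallback sets out from 34 and returns at 37. Oxidation (Dess–Martin periodinane) gives the aldehyde F5, a far more reactive electrophile. Intramolecular aldol addition of the ester dienolate (LiHMDS, high dilution, −78 °C) gives the β-hydroxy ester F6. Dehydration (Burgess reagent) gives the cross-conjugated dienoate F7. Conjugate reduction of its C7=C8 bond with Stryker's reagent and α-protonation then gives 37.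

3. Step 19. The nucleophile must enter cis to the propyl group, so elimination to a cyclopentadiene may compete with substitution. The fallback sets out from 27 and returns at 29. Buffered Dess–Martin oxidation gives the β,γ-unsaturated ketone F8. It is reduced at once with L-Selectride at −78 °C, where hydride delivery anti to the propyl group gives the cis alcohol 29 without the chloroacetate.

**Further compounds**

F1 | step 22 | 1-[(2S,3S,4S,6R)-3-(tert-butyldimethylsilyloxy)-4,6-dimethyl-6-[2-(triethylsilyloxy)ethyl]tetrahydro-2H-pyran-2-yl]propan-2-one | CC[Si](CC)(CC)OCC[C@@]1(C)C[C@H](C)[C@H](O[Si](C)(C)C(C)(C)C)[C@H](CC(C)=O)O1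
F2 | step 22 | 3-[(2S,3S,4S,6R)-3-(tert-butyldimethylsilyloxy)-4,6-dimethyl-6-[2-(triethylsilyloxy)ethyl]tetrahydro-2H-pyran-2-yl]prop-1-en-2-yl trifluoromethanesulfonate | CC[Si](CC)(CC)OCC[C@@]1(C)C[C@H](C)[C@H](O[Si](C)(C)C(C)(C)C)[C@H](CC(=C)OS(=O)(=O)C(F)(F)F)O1
F3 | step 22 | methyl 2-[(4R,5S)-4-(tert-butyldimethylsilyloxy)-5-propyl-2-(4,4,5,5-tetramethyl-1,3,2-dioxaborolan-2-yl)cyclopent-1-en-1-yl]acetate | CCC[C@H]1C(CC(=O)OC)=C(B2OC(C)(C)C(C)(C)O2)C[C@H]1O[Si](C)(C)C(C)(C)C
F4 | step 22 | diene analogue of 33 with C19=C20 methylene | CC[Si](CC)(CC)OCC[C@@]1(C)C[C@H](C)[C@H](O[Si](C)(C)C(C)(C)C)[C@H](CC(=C)C2=C(CC(=O)OC)[C@H](CCC)[C@H](O[Si](C)(C)C(C)(C)C)C2)O1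
F5 | step 25 | C8 aldehyde from 34 | O=CC[C@@]1(C)C[C@H](C)[C@H](O[Si](C)(C)C(C)(C)C)[C@H](C[C@H](C)C2=C(CC(=O)OC)[C@H](CCC)[C@H](O[Si](C)(C)C(C)(C)C)C2)O1
F6 | step 25 | 8-hydroxy analogue of 37 (aldol product, C7 and C8 epimers) | CCC[C@H]1C=4C(C(=O)OC)C(O)C[C@@]3(C)C[C@H](C)[C@H](O[Si](C)(C)C(C)(C)C)[C@H](C[C@H](C)C4C[C@H]1O[Si](C)(C)C(C)(C)C)O3
F7 | step 25 | 7,8-dehydro analogue of 37 (cross-conjugated dienoate) | CCC[C@H]1C=4C(C(=O)OC)=CC[C@@]3(C)C[C@H](C)[C@H](O[Si](C)(C)C(C)(C)C)[C@H](C[C@H](C)C4C[C@H]1O[Si](C)(C)C(C)(C)C)O3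
F8 | step 19 | methyl 2-[(5S)-4-oxo-5-propyl-2-(trifluoromethanesulfonyloxy)cyclopent-1-en-1-yl]acetate | CCC[C@H]1C(CC(=O)OC)=C(OS(=O)(=O)C(F)(F)F)CC1=O
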